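**Strategy**

Everything rests on disconnecting the single bond between the benzylic CH2 on C1 of the aromatic ring (ortho to the free C2 phenol) and the vinylic CH of the E-trisubstituted alkene in the linker to the hydrindanone. The key step exploits that this bond joins an activated sp3 benzylic carbon to an sp2 carbon of fixed geometry: a Negishi coupling of a silyl-protected benzylic zinc chloride with the complete, unprotected hydrindanone E-alkenyl iodide forms it in one operation with retention. The iodide arises from a de Mayo photocycloaddition of a dioxinone with 1,2-dimethylcyclopentene (cis vicinal quaternary carbons), sulfone acylation with retro-aldol opening, and an enol-ether aldol closing the cyclohexanone ring.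

Key step: step 14

Remark: compounds 1, 6, 7, 10 and 18 are taken as commercial; γ-hydroxy ketones (14, 15, 17, 25, 26) are written in the open form although they may sit partly as five-membered hemiketals; the absolute configuration of resolved 12 is to be confirmed by anomalous-dispersion crystallography of an iodine-containing descendant.

**Route**

Step 1
Reactants: 1 prop-2-yn-1-ol
Product: 3 (E)-3-iodo-2-methylprop-2-en-1-ol, via alkenylalane 2 (not isolated)
Conditions: AlMe3 (3 equiv), Cp2ZrCl2 (0.25 equiv), CH2Cl2, 0 → 25 °C; then I2, THF, −30 → 0 °C; aq. K2CO3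
Reagents that add atoms: trimethylaluminium, C[Al](C)C; iodine, II
Why: Zirconium-catalysed Negishi carboalumination adds methyl and aluminium syn across the terminal alkyne (aluminium on the terminal carbon), and iodinolysis with retention should give the E-2-methyl-1-iodoalkene, which fixes the alkene geometry of the target at the outset.

Step 2
Reactants: 3 (E)-3-iodo-2-methylprop-2-en-1-ol
Product: 5 (E)-[(3-iodo-2-methylprop-2-en-1-yl)sulfonyl]benzene, via allylic mesylate 4 (not isolated)
Conditions: MsCl, Et3N, CH2Cl2, −10 °C; then PhSO2Na, DMF, 25 °C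
Reagents that add atoms: sodium benzenesulfinate, [Na+].[O-]S(=O)c1ccccc1
Why: Mesylation followed by SN2 S-alkylation of the sulfinate at the primary allylic carbon should give the allylic sulfone without touching the alkenyl iodide or its geometry.

Step 3
Reactants: 6 2,2,6-trimethyl-4H-1,3-dioxin-4-one; 7 3-bromo-2-methylprop-1-ene
Product: 8 2,2-dimethyl-6-(3-methylbut-3-en-1-yl)-4H-1,3-dioxin-4-one
Conditions: LiN(iPr)2, THF–DMPU, −78 °C; then 7, −78 → −20 °C
Reagents that add atoms: none
Why: Kinetic deprotonation gives the lithium dienolate of the dioxinone, which is alkylated by reactive allylic halides at the γ-carbon (the former C6 methyl group), a known vinylogous ester alkylation.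

Step 4
Reactants: 8 2,2-dimethyl-6-(3-methylbut-3-en-1-yl)-4H-1,3-dioxin-4-one
Product: 9 6-(3-hydroxy-3-methylbutyl)-2,2-dimethyl-4H-1,3-dioxin-4-one
Conditions: Co(acac)2 (20 mol %), PhSiH3, O2 (1 atm), THF, 25 °C
Reagents that add atoms: dioxygen, O=O
Why: Mukaiyama hydration by hydrogen-atom transfer is Markovnikov-selective for the electron-rich 1,1-disubstituted alkene and should leave the electron-poor dioxinone double bond alone, giving the tertiary alcohol and removing the alkene that would otherwise add intramolecularly in step 5.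

Step 5
Reactants: 9 6-(3-hydroxy-3-methylbutyl)-2,2-dimethyl-4H-1,3-dioxin-4-one; 10 1,2-dimethylcyclopentene
Product: 11 racemic cis-anti-cis photoadduct (cyclobutane fused to the dioxanone and to the dimethylcyclopentane)
Conditions: hν (medium-pressure Hg lamp, Pyrex filter), 10 (10 equiv), MeCN–acetone 9:1, 0 °C
Reagents that add atoms: none
Why: The [2+2] photocycloaddition (first stage of a de Mayo reaction) of the excited dioxinone to the symmetrical tetrasubstituted alkene raises no regiochemical question and necessarily gives a cis-fused cyclobutane–cyclopentane, which fixes the two methyl-bearing quaternary carbons cis to each other; the adduct is racemic, is expected to be mainly cis-anti-cis, and its two dioxinone-derived cyclobutane carbons lose their stereochemistry in step 7.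

Step 6
Reactants: 11 racemic cis-anti-cis photoadduct
Product: 12 photoadduct, single enantiomer (methyl-bearing carbons configured as C3a and C7a of the target)
Conditions: preparative chromatography on a chiral stationary phase (supercritical CO2–MeOH)
Reagents that add atoms: none
Why: Resolution of the racemate on a chiral stationary phase supplies the enantiomer whose two quaternary carbons have the absolute configuration of the target, because auxiliary control of dioxinone photocycloadditions is judged too weak to rely on.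

Step 7
Reactants: 12 photoadduct (single enantiomer); 5 (E)-[(3-iodo-2-methylprop-2-en-1-yl)sulfonyl]benzene
Product: 14 (E)-1-[(1R,2R)-2-(4-hydroxy-4-methylpentanoyl)-1,2-dimethylcyclopentyl]-5-iodo-4-methyl-3-(phenylsulfonyl)pent-4-en-2-one (epimers at C3), via cyclobutanol keto sulfone 13 (not isolated)
Conditions: 5 (2.5 equiv), LiN(SiMe3)2 (3.5 equiv), THF, −78 → −20 °C; aq. NH4Cl; then Et3N (cat.), CH2Cl2, 25 °C
Reagents that add atoms: none
Why: Claisen-type acylation of the α-lithiated allylic sulfone (α-selective and geometrically stable at low temperature) at the acylal carbonyl releases acetone and a cyclobutanol β-keto sulfone, whose strain-driven retro-aldol cleavage (second stage of the de Mayo reaction) should unveil the 1,5-diketone with both quaternary stereocentres untouched.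

Step 8
Reactants: 14 β-keto sulfone
Product: 15 (E)-1-[(1R,2R)-2-(4-hydroxy-4-methylpentanoyl)-1,2-dimethylcyclopentyl]-5-iodo-4-methylpent-4-en-2-one
Conditions: SmI2 (2.5 equiv), THF–MeOH, −78 °C
Reagents that add atoms: none
Why: Reductive desulfonylation of the β-keto sulfone by samarium diiodide gives a dienolate that methanol protonates kinetically at the α-carbon, so the β,γ-alkene stays out of conjugation and the alkenyl iodide (inert to SmI2 at −78 °C without a polar additive) should survive.

Step 9
Reactants: 15 diketone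
Product: 17 (3aR,5R,6S,7aR)-6-hydroxy-5-(2-hydroxy-2-methylpropyl)-6-[(2E)-3-iodo-2-methylprop-2-en-1-yl]-3a,7a-dimethyloctahydro-4H-inden-4-one, via dihydrofuran 16 (not isolated)
Conditions: PPTS (cat.), 4 Å MS, benzene, 60 °C; then TiCl4 (1.1 equiv), 2,6-di-tert-butyl-4-methylpyridine, CH2Cl2, −78 °C; aq. NaHCO3
Reagents that add atoms: water, O
Why: Only the γ-hydroxy ketone can cyclodehydrate, so dihydrofuran 16 is a regiospecific enol ether of the hindered ketone, and its Mukaiyama-type aldol addition to the TiCl4-activated side-arm ketone (6-enolendo-exo-trig, no base, hence no conjugation of the β,γ-alkene) should pass through a chair with the alkenylmethyl group equatorial and the titanium-bound oxygen axial, C5 then settling equatorial on work-up, whereas the choice between the two chairs that put the new hydroxyl cis or trans to the angular methyl groups is only weakly biased by the substrate, so 17 may have to be separated from its (5S,6R)-diastereomer.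

Step 10
Reactants: 18 4-methoxy-2-methylphenol
Product: 19 2-hydroxy-5-methoxy-3-methylbenzaldehyde
Conditions: MgCl2, Et3N, (CH2O)n, MeCN, reflux; aq. HCl work-up
Reagents that add atoms: paraformaldehyde (as formaldehyde), C=O
Why: Magnesium-phenoxide-directed ortho-formylation (Casnati–Skattebøl) is specific for the single free ortho position, the para position being blocked by the methoxy group.

Step 11
Reactants: 19 2-hydroxy-5-methoxy-3-methylbenzaldehyde
Product: 20 2-[(tert-butyldimethylsilyl)oxy]-5-methoxy-3-methylbenzaldehyde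
Conditions: TBSCl, imidazole, DMAP (cat.), DMF, 40 °C
Reagents that add atoms: tert-butyldimethylsilyl chloride, CC(C)(C)[Si](C)(C)Cl
Why: Silylation of the phenol blocks o-quinone methide formation from the later benzylic chloride and zinc reagent and is removable by fluoride at the end.

Step 12
Reactants: 20 2-[(tert-butyldimethylsilyl)oxy]-5-methoxy-3-methylbenzaldehyde
Product: 21 {2-[(tert-butyldimethylsilyl)oxy]-5-methoxy-3-methylphenyl}methanol
Conditions: NaBH4, MeOH–THF, 0 °C
Reagents that add atoms: none
Why: Borohydride reduces the aldehyde chemoselectively to the benzylic alcohol at 0 °C, where aryl-to-alkyl silyl migration is slow.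

Step 13
Reactants: 21 {2-[(tert-butyldimethylsilyl)oxy]-5-methoxy-3-methylphenyl}methanol
Product: 23 tert-butyl[2-(chloromethyl)-4-methoxy-6-methylphenoxy]dimethylsilane, via benzylic mesylate 22 (not isolated)
Conditions: MsCl, Et3N, LiCl, THF, 0 → 25 °C
Reagents that add atoms: lithium chloride, [Li+].[Cl-]
Why: Mesylation and in situ chloride displacement at the activated benzylic position give the chloride under non-acidic conditions that spare the aryl silyl ether.

Step 14
Reactants: 23 tert-butyl[2-(chloromethyl)-4-methoxy-6-methylphenoxy]dimethylsilane; 17 hydrindanone E-alkenyl iodide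
Product: 25 (3aR,5R,6R,7aR)-6-[(2E)-4-{2-[(tert-butyldimethylsilyl)oxy]-5-methoxy-3-methylphenyl}-2-methylbut-2-en-1-yl]-6-hydroxy-5-(2-hydroxy-2-methylpropyl)-3a,7a-dimethyloctahydro-4H-inden-4-one, via benzylic zinc chloride 24 (not isolated)
Conditions: 23 (3 equiv), Zn dust (activated), LiCl, THF, 25 °C; then 17, Pd(OAc)2 (2 mol %), SPhos (4 mol %), THF, 25 °C, slow addition of 24
Reagents that add atoms: none
Why: The alkenyl C–I bond of 17 adds oxidatively to zerovalent palladium (formed in situ from Pd(OAc)2 and SPhos) with retention, the benzylic zinc chloride 24 transmetallates, and reductive elimination forms the bond between the benzylic CH2 and the vinylic CH. The closest known reaction type is the Negishi coupling of benzylic zinc halides with alkenyl iodides. No ring is closed and no stereocentre is created; the E geometry set in step 1 is carried through unchanged. The step needs chemoselectivity for the C–I bond beside a hindered ketone, a base-sensitive β-hydroxy ketone and two tertiary alcohols: the organozinc is weakly basic and does not add to ketones at 25 °C, the medium is neutral (no retro-aldol), and the excess of 24 covers slow protonolysis by the hydroxyls. The ortho silyl ether prevents o-quinone methide formation, and slow addition limits homocoupling.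

Step 15
Reactants: 25 silyl-protected coupling product
Product: 26 (3aR,5R,6R,7aR)-6-hydroxy-6-[(2E)-4-(2-hydroxy-5-methoxy-3-methylphenyl)-2-methylbut-2-en-1-yl]-5-(2-hydroxy-2-methylpropyl)-3a,7a-dimethyloctahydro-4H-inden-4-one (target)
Conditions: TBAF, AcOH (1:1), THF, 0 °C
Reagents that add atoms: none
Why: Buffered fluoride cleaves the aryl silyl ether quickly and selectively, and the acetic acid buffer should suppress retro-aldol cleavage or dehydration of the β-hydroxy ketone.

**Compound list**

1 | prop-2-yn-1-ol | C#CCO | starting material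
2 | (E)-alkenylalane: dimethylaluminium on the terminal alkene carbon, cis to the 2-methyl group, oxygen as dimethylaluminium alkoxide | C[Al](C)/C=C(\C)CO[Al](C)C | intermediate
3 | (E)-3-iodo-2-methylprop-2-en-1-ol | I/C=C(\C)CO | intermediate
4 | (E)-3-iodo-2-methylprop-2-en-1-yl methanesulfonate | I/C=C(\C)COS(C)(=O)=O | intermediate
5 | (E)-[(3-iodo-2-methylprop-2-en-1-yl)sulfonyl]benzene | I/C=C(\C)CS(=O)(=O)c1ccccc1 | intermediate
6 | 2,2,6-trimethyl-4H-1,3-dioxin-4-one | CC1=CC(=O)OC(C)(C)O1 | starting material
7 | 3-bromo-2-methylprop-1-ene | C=C(C)CBr | starting material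
8 | 2,2-dimethyl-6-(3-methylbut-3-en-1-yl)-4H-1,3-dioxin-4-one | C=C(C)CCC1=CC(=O)OC(C)(C)O1 | intermediate
9 | 6-(3-hydroxy-3-methylbutyl)-2,2-dimethyl-4H-1,3-dioxin-4-one | CC(C)(O)CCC1=CC(=O)OC(C)(C)O1 | intermediate
10 | 1,2-dimethylcyclopentene | CC1=C(C)CCC1 | starting material
11 | racemic cis-anti-cis photoadduct: 2,2-dimethyl-1,3-dioxan-4-one cis-fused at C5–C6 to a cyclobutane that is cis-fused to the cyclopentane at its two methyl-bearing carbons; C6 carries the 3-hydroxy-3-methylbutyl chain; dioxanone and cyclopentane on opposite faces of the cyclobutane (SMILES shows the enantiomer carried forward; its mirror image is present in equal amount) | CC(C)(O)CC[C@@]12OC(C)(C)OC(=O)[C@@H]1[C@@]1(C)CCC[C@@]21C | intermediate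
12 | the same photoadduct as a single enantiomer, configuration as in the SMILES | CC(C)(O)CC[C@@]12OC(C)(C)OC(=O)[C@@H]1[C@@]1(C)CCC[C@@]21C | intermediate
13 | cyclobutanol β-keto sulfone: cis-fused 1,5-dimethylbicyclo[3.2.0]heptane with a tertiary OH and the 3-hydroxy-3-methylbutyl chain on C6 and the 2-(phenylsulfonyl)-4-iodo-3-methylbut-3-enoyl group on C7 | CC(C)(O)CC[C@@]1(O)[C@H](C(=O)C(/C(C)=C/I)S(=O)(=O)c2ccccc2)[C@@]2(C)CCC[C@@]12C | intermediate
14 | (E)-1-[(1R,2R)-2-(4-hydroxy-4-methylpentanoyl)-1,2-dimethylcyclopentyl]-5-iodo-4-methyl-3-(phenylsulfonyl)pent-4-en-2-one (C3 epimers) | CC(C)(O)CCC(=O)[C@]1(C)CCC[C@]1(C)CC(=O)C(/C(C)=C/I)S(=O)(=O)c1ccccc1 | intermediate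
15 | (E)-1-[(1R,2R)-2-(4-hydroxy-4-methylpentanoyl)-1,2-dimethylcyclopentyl]-5-iodo-4-methylpent-4-en-2-one | CC(C)(O)CCC(=O)[C@]1(C)CCC[C@]1(C)CC(=O)C/C(C)=C/I | intermediate
16 | (E)-1-[(1R,2R)-2-(5,5-dimethyl-4,5-dihydrofuran-2-yl)-1,2-dimethylcyclopentyl]-5-iodo-4-methylpent-4-en-2-one | CC1(C)CC=C(O1)[C@]1(C)CCC[C@]1(C)CC(=O)C/C(C)=C/I | intermediate
17 | (3aR,5R,6S,7aR)-6-hydroxy-5-(2-hydroxy-2-methylpropyl)-6-[(2E)-3-iodo-2-methylprop-2-en-1-yl]-3a,7a-dimethyloctahydro-4H-inden-4-one (cis ring fusion; OH, both angular methyls and the C5 side chain on one face) | I/C=C(\C)C[C@@]1(O)C[C@@]2(C)CCC[C@@]2(C)C(=O)[C@@H]1CC(C)(C)O | intermediate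
18 | 4-methoxy-2-methylphenol | COc1ccc(O)c(C)c1 | starting material
19 | 2-hydroxy-5-methoxy-3-methylbenzaldehyde | COc1cc(C)c(O)c(C=O)c1 | intermediate
20 | 2-[(tert-butyldimethylsilyl)oxy]-5-methoxy-3-methylbenzaldehyde | COc1cc(C)c(O[Si](C)(C)C(C)(C)C)c(C=O)c1 | intermediate
21 | {2-[(tert-butyldimethylsilyl)oxy]-5-methoxy-3-methylphenyl}methanol | COc1cc(C)c(O[Si](C)(C)C(C)(C)C)c(CO)c1 | intermediate
22 | 2-[(tert-butyldimethylsilyl)oxy]-5-methoxy-3-methylbenzyl methanesulfonate | COc1cc(C)c(O[Si](C)(C)C(C)(C)C)c(COS(C)(=O)=O)c1 | intermediate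
23 | tert-butyl[2-(chloromethyl)-4-methoxy-6-methylphenoxy]dimethylsilane | COc1cc(C)c(O[Si](C)(C)C(C)(C)C)c(CCl)c1 | intermediate
24 | {2-[(tert-butyldimethylsilyl)oxy]-5-methoxy-3-methylbenzyl}zinc chloride | COc1cc(C)c(O[Si](C)(C)C(C)(C)C)c(C[Zn]Cl)c1 | intermediate
25 | (3aR,5R,6R,7aR)-6-[(2E)-4-{2-[(tert-butyldimethylsilyl)oxy]-5-methoxy-3-methylphenyl}-2-methylbut-2-en-1-yl]-6-hydroxy-5-(2-hydroxy-2-methylpropyl)-3a,7a-dimethyloctahydro-4H-inden-4-one | COc1cc(C)c(O[Si](C)(C)C(C)(C)C)c(C/C=C(\C)C[C@@]2(O)C[C@@]3(C)CCC[C@@]3(C)C(=O)[C@@H]2CC(C)(C)O)c1 | intermediate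
26 | (3aR,5R,6R,7aR)-6-hydroxy-6-[(2E)-4-(2-hydroxy-5-methoxy-3-methylphenyl)-2-methylbut-2-en-1-yl]-5-(2-hydroxy-2-methylpropyl)-3a,7a-dimethyloctahydro-4H-inden-4-one | COc1cc(C)c(O)c(C/C=C(\C)C[C@@]2(O)C[C@@]3(C)CCC[C@@]3(C)C(=O)[C@@H]2CC(C)(C)O)c1 | target

**Step count and risks**

Total step count: 15. Longest linear sequence: 9 steps (steps 3, 4, 5, 6, 7, 8, 9, 14, 15, from dioxinone 6).

Steps most likely to fail:

1. Step 9. The two chair transition states differ only in whether the angular methyl groups or the cyclopentane methylenes flank the forming bond, so facial selectivity may be poor; the Lewis acid may also dehydrate the tertiary ketol. The fallback sets out from 15 and comes back at 17, and hands the choice of chair to a chiral catalyst. Dihydrofuran 16 is generated as before and treated with PhSeCl at −78 °C and then water to give the α-phenylselanyl ketone F1. Oxidation with H2O2/pyridine and selenoxide syn-elimination give the E-enone F2, a regiospecific dehydrogenation of the hindered ketone. TESOTf/2,6-lutidine gives the triethylsilyl ether F3. A ligand-controlled copper hydride reductive aldol cyclisation (Cu(OAc)2·H2O, DTBM-SEGPHOS of the matched hand, 1,1,3,3-tetramethyldisiloxane, toluene, −20 °C) delivers hydride to the enone β-carbon, and the chiral copper enolate closes onto the side-arm ketone to give the silyl-protected ketol F4. HF·pyridine in THF returns 17.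

2. Step 7. The bulky sulfonyl carbanion may add slowly to the neopentyl-type acylal carbonyl, and the iodo-substituted allyl anion may lose its geometry or decompose on warming. The fallback sets out from 12 and comes back at 15, and builds the side arm by carbometalation instead. iBu2AlH (CH2Cl2, −78 °C) reduces the acylal to the lactol, which loses acetone and undergoes retro-aldol cleavage on work-up to the keto aldehyde F5. Zinc-mediated Barbier propargylation (propargyl bromide, Zn, THF) adds selectively to the aldehyde to give the homopropargylic alcohol F6. CSA, MeOH and HC(OMe)3 mask the γ-hydroxy ketone as the cyclic methyl ketal F7. Zirconium-catalysed carboalumination and iodinolysis (AlMe3, Cp2ZrCl2, CH2Cl2, −20 °C; then I2) give the E-alkenyl iodide F8. Dess–Martin oxidation gives the ketone F9, and aqueous acetic acid removes the ketal to return 15.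

3. Step 14. Protonolysis of the benzylic zinc reagent by the two tertiary hydroxyls and Wurtz-type homocoupling may outrun the cross-coupling. The fallback sets out from 23 (with 17) and comes back at 25. Bu3SnLi (THF, −78 °C) converts 23 into the benzylstannane F10, which is not basic. Stille coupling of F10 with 17 (Pd2(dba)3, AsPh3, CuI, DMF, 45 °C) should then give 25 under neutral conditions.

Further compounds
F1 | step 9 | (E)-1-[(1R,2R)-2-(4-hydroxy-4-methyl-2-(phenylselanyl)pentanoyl)-1,2-dimethylcyclopentyl]-5-iodo-4-methylpent-4-en-2-one (selenide epimers) | CC(C)(O)CC([Se]c1ccccc1)C(=O)[C@]1(C)CCC[C@]1(C)CC(=O)C/C(C)=C/I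
F2 | step 9 | (E)-1-{(1R,2R)-2-[(E)-4-hydroxy-4-methylpent-2-enoyl]-1,2-dimethylcyclopentyl}-5-iodo-4-methylpent-4-en-2-one | CC(C)(O)/C=C/C(=O)[C@]1(C)CCC[C@]1(C)CC(=O)C/C(C)=C/I
F3 | step 9 | triethylsilyl ether of F2 at the tertiary hydroxyl | CC[Si](CC)(CC)OC(C)(C)/C=C/C(=O)[C@]1(C)CCC[C@]1(C)CC(=O)C/C(C)=C/I
F4 | step 9 | (3aR,5R,6S,7aR)-6-hydroxy-6-[(2E)-3-iodo-2-methylprop-2-en-1-yl]-3a,7a-dimethyl-5-{2-methyl-2-[(triethylsilyl)oxy]propyl}octahydro-4H-inden-4-one | I/C=C(\C)C[C@@]1(O)C[C@@]2(C)CCC[C@@]2(C)C(=O)[C@@H]1CC(C)(C)O[Si](CC)(CC)CC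
F5 | step 7 | 2-[(1R,2R)-2-(4-hydroxy-4-methylpentanoyl)-1,2-dimethylcyclopentyl]acetaldehyde | CC(C)(O)CCC(=O)[C@]1(C)CCC[C@]1(C)CC=O
F6 | step 7 | 1-[(1R,2R)-2-(4-hydroxy-4-methylpentanoyl)-1,2-dimethylcyclopentyl]pent-4-yn-2-ol (carbinol epimers) | CC(C)(O)CCC(=O)[C@]1(C)CCC[C@]1(C)CC(O)CC#C
F7 | step 7 | 1-[(1R,2R)-2-(2-methoxy-5,5-dimethyloxolan-2-yl)-1,2-dimethylcyclopentyl]pent-4-yn-2-ol (epimers at ketal and carbinol carbons) | COC1(CCC(C)(C)O1)[C@]1(C)CCC[C@]1(C)CC(O)CC#C
F8 | step 7 | (E)-1-[(1R,2R)-2-(2-methoxy-5,5-dimethyloxolan-2-yl)-1,2-dimethylcyclopentyl]-5-iodo-4-methylpent-4-en-2-ol | COC1(CCC(C)(C)O1)[C@]1(C)CCC[C@]1(C)CC(O)C/C(C)=C/I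
F9 | step 7 | (E)-1-[(1R,2R)-2-(2-methoxy-5,5-dimethyloxolan-2-yl)-1,2-dimethylcyclopentyl]-5-iodo-4-methylpent-4-en-2-one | COC1(CCC(C)(C)O1)[C@]1(C)CCC[C@]1(C)CC(=O)C/C(C)=C/I
F10 | step 14 | tributyl{2-[(tert-butyldimethylsilyl)oxy]-5-methoxy-3-methylbenzyl}stannane | COc1cc(C)c(O[Si](C)(C)C(C)(C)C)c(C[Sn](CCCC)(CCCC)CCCC)c1
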